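**Strategy.** Sideroxylonal A is cut across its dihydropyran ring at O1–C2 and C3–C4, a retro oxa-Diels–Alder that uncovers a hidden duplication. Ring A with C4 and its isobutyl group, and ring B with C2, C3 and the isopropyl group, are the same formylated phloroglucinol bearing one five-carbon chain, once as ortho-quinone methide and once as its styrene tautomer. A single benzylic alcohol monomer is therefore dehydrated by a chiral phosphoric acid and dimerised in one operation, which closes the pyran ring at O1–C2, forms C3–C4 and sets C2, C3 and C4. The precursor is half the size of the product and carries only a racemic carbinol centre that is erased on the way.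

Key step: step 3

Remark on availability: compound 1 is taken as a purchasable building block (it is sold as a linker for covalent organic frameworks).

Remark on the sense of induction: the (R)-configured acid is assumed to lead to the (2R,3R,4S) series; this cannot be derived from first principles here and would have to be confirmed, and the (S)-configured acid is used if it proves opposite.

Step 1
Reactants: 1 2,4,6-trimethoxybenzene-1,3,5-tricarbaldehyde
Product: 2 2-hydroxy-4,6-dimethoxybenzene-1,3,5-tricarbaldehyde
Conditions: BCl3 (1.05 equiv), CH2Cl2, −78 to 0 °C; then H2O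
Reagents that add atoms: none
Why: Chelation-assisted ether cleavage (Lewis acid dealkylation): BCl3 bridges a formyl oxygen and a neighbouring methoxy oxygen, chloride removes the methyl group, and the chelated aryloxyboron dichloride so formed ties up the single equivalent of reagent, so that one of the three equivalent ethers should be cleaved and no more; no stereocentre is formed.

Step 2
Reactants: 2 2-hydroxy-4,6-dimethoxybenzene-1,3,5-tricarbaldehyde; 3 isobutylmagnesium bromide
Product: 4 4-hydroxy-5-(1-hydroxy-3-methylbutyl)-2,6-dimethoxybenzene-1,3-dicarbaldehyde (racemic; used without long storage)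
Conditions: 3 (2.1 equiv), THF, −78 to −20 °C; then aqueous NaH2PO4/Na2HPO4 (pH 7)
Reagents that add atoms: isobutylmagnesium bromide (compound 3), CC(C)C[Mg]Br
Why: Grignard addition to a magnesium phenoxide of the salicylaldehyde type: the first equivalent of 3 forms the phenoxide, which holds magnesium next to the two equivalent ortho formyl groups and so should steer the second equivalent to one of them rather than to the remote formyl group between the two methoxy groups, while the resulting dianion resists further addition; the new carbinol centre is racemic and is erased in step 3.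

Step 3
Reactants: 4 4-hydroxy-5-(1-hydroxy-3-methylbutyl)-2,6-dimethoxybenzene-1,3-dicarbaldehyde (two molecules)
Product: 7 (2R,3R,4S)-2-(3,5-diformyl-2-hydroxy-4,6-dimethoxyphenyl)-5,7-dimethoxy-4-(2-methylpropyl)-3-(propan-2-yl)-3,4-dihydro-2H-1-benzopyran-6,8-dicarbaldehyde, via ortho-quinone methide 5 (not isolated), via (E)-2-hydroxystyrene 6 (not isolated)
Conditions: (R)-3,3'-bis(2,4,6-triisopropylphenyl)-1,1'-binaphthyl-2,2'-diyl hydrogen phosphate (10 mol %), 5 Å molecular sieves, PhMe (0.2 M), 25 °C
Reagents that add atoms: none
Why: The acid dehydrates 4 to the ortho-quinone methide 5, part of which tautomerises (acid-mediated 1,5-hydrogen shift) to the (E)-2-hydroxystyrene 6, and the phosphate, hydrogen-bonded to the carbonyl oxygen of 5 and to the phenol of 6, unites the two in an asynchronous inverse-electron-demand oxa-Diels–Alder reaction in which C3–C4 bonding leads and the quinone methide oxygen (O1) closes onto the benzylic carbon C2. The closest known reaction type is the chiral phosphoric acid-catalysed [4+2] cycloaddition of ortho-hydroxybenzyl alcohols with 2-hydroxystyrenes to 2-arylchromans, the racemic counterpart being the acid-catalysed dimerisation of 2-alkenylphenols. The dihydropyran ring is closed by the cycloaddition itself; in the stepwise limit the closure is a 6-exo-trig oxa-Michael addition of the ring A oxygen to the ring B quinone methide. C4 is controlled by the catalyst, which shields one face of 5; C3 follows from the exo placement of the twisted, di-ortho-substituted ring B, which puts the isopropyl group endo to the (E)-configured diene (3,4-cis); C2 follows from the (E)-geometry of 6, transferred suprafacially (2,3-trans), and any reversible opening of O1–C2 under the acid should return to this more stable arrangement. The step needs cross-selectivity, head-to-tail regioselectivity and exo topicity: both aromatic rings are fully substituted so no Friedel–Crafts position competes, the matched polarisation of 5 (electrophilic methide carbon) and 6 (nucleophilic β-carbon) fixes the orientation, and the bulk of ring B should secure the exo mode.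

Step 4
Reactants: 7 (2R,3R,4S)-2-(3,5-diformyl-2-hydroxy-4,6-dimethoxyphenyl)-5,7-dimethoxy-4-(2-methylpropyl)-3-(propan-2-yl)-3,4-dihydro-2H-1-benzopyran-6,8-dicarbaldehyde
Product: 8 sideroxylonal A, (2R,3R,4S)-2-(3,5-diformyl-2,4,6-trihydroxyphenyl)-5,7-dihydroxy-4-(2-methylpropyl)-3-(propan-2-yl)-3,4-dihydro-2H-1-benzopyran-6,8-dicarbaldehyde
Conditions: BCl3 (8 equiv), CH2Cl2, −78 to 0 °C; then H2O
Reagents that add atoms: none
Why: Chelation-assisted ether cleavage: each of the four methoxy groups lies ortho to a formyl group and should be cleaved by BCl3 as in step 1, C3 and C4 are not touched, and if the benzylic ring ether at C2 opens under the Lewis acid it should reclose on work-up to the more stable 2,3-trans arrangement.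

**Compound list**

1 | 2,4,6-trimethoxybenzene-1,3,5-tricarbaldehyde | COc1c(C=O)c(OC)c(C=O)c(OC)c1C=O | starting material
2 | 2-hydroxy-4,6-dimethoxybenzene-1,3,5-tricarbaldehyde | O=Cc1c(O)c(C=O)c(OC)c(C=O)c1OC | intermediate
3 | isobutylmagnesium bromide | CC(C)C[Mg]Br | starting material
4 | 4-hydroxy-5-(1-hydroxy-3-methylbutyl)-2,6-dimethoxybenzene-1,3-dicarbaldehyde (racemic) | CC(C)CC(O)c1c(O)c(C=O)c(OC)c(C=O)c1OC | intermediate
5 | (5E)-2,4-dimethoxy-5-(3-methylbutylidene)-6-oxocyclohexa-1,3-diene-1,3-dicarbaldehyde (ortho-quinone methide, not isolated) | CC(C)C/C=C1/C(=O)C(C=O)=C(OC)C(C=O)=C1OC | intermediate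
6 | 4-hydroxy-2,6-dimethoxy-5-[(1E)-3-methylbut-1-en-1-yl]benzene-1,3-dicarbaldehyde (not isolated) | CC(C)/C=C/c1c(O)c(C=O)c(OC)c(C=O)c1OC | intermediate
7 | (2R,3R,4S)-2-(3,5-diformyl-2-hydroxy-4,6-dimethoxyphenyl)-5,7-dimethoxy-4-(2-methylpropyl)-3-(propan-2-yl)-3,4-dihydro-2H-1-benzopyran-6,8-dicarbaldehyde | CC(C)C[C@@H]1c2c(OC)c(C=O)c(OC)c(C=O)c2O[C@@H](c2c(O)c(C=O)c(OC)c(C=O)c2OC)[C@@H]1C(C)C | intermediate
8 | sideroxylonal A, (2R,3R,4S)-2-(3,5-diformyl-2,4,6-trihydroxyphenyl)-5,7-dihydroxy-4-(2-methylpropyl)-3-(propan-2-yl)-3,4-dihydro-2H-1-benzopyran-6,8-dicarbaldehyde | CC(C)C[C@@H]1c2c(O)c(C=O)c(O)c(C=O)c2O[C@@H](c2c(O)c(C=O)c(O)c(C=O)c2O)[C@@H]1C(C)C | target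

Total step count: 4. Longest linear sequence: 4 steps (1 → 2 → 4 → 7 → 8).

**Steps most likely to fail**

Step 3. The chiral acid may discriminate poorly between the two faces of the quinone methide, because the substrates are internally hydrogen-bonded and fairly acidic and an uncatalysed background dimerisation can compete; the exo topicity may erode as well. The fallback gives up catalyst control for resolution. Setting out from 4, the dimerisation is run with an achiral acid (diphenyl phosphate, 5 Å molecular sieves, PhMe, 25 °C). Through 5 and 6 it should give the racemate made up of 7 and its enantiomer (2S,3S,4R)-2-(3,5-diformyl-2-hydroxy-4,6-dimethoxyphenyl)-5,7-dimethoxy-4-(2-methylpropyl)-3-(propan-2-yl)-3,4-dihydro-2H-1-benzopyran-6,8-dicarbaldehyde F1. Diastereomers are removed on silica, and the racemate is resolved by preparative chromatography on a chiral stationary phase (amylose tris(3,5-dimethylphenylcarbamate) on silica). This returns the route to 7.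

Step 2. The isobutyl group may be delivered to the formyl group para to the phenoxide or to more than one formyl group, or hydride transfer from the β-position of the Grignard reagent may reduce the aldehyde instead of adding to it. The fallback replaces the Grignard reagent by a hydroxyl-directed allylboration followed by hydrogenation. Setting out from 2, 2-methylallylboronic acid pinacol ester (Et3N, CH2Cl2, 25 °C, aqueous work-up) is bound by the phenol and should deliver the methallyl group through a six-membered chair to the neighbouring formyl group only. This gives 4-hydroxy-5-(1-hydroxy-3-methylbut-3-en-1-yl)-2,6-dimethoxybenzene-1,3-dicarbaldehyde F2. Hydrogenation of its 1,1-disubstituted alkene with RhCl(PPh3)3 (5 mol %) and H2 (1 atm) in benzene at 25 °C should leave the aryl aldehydes and the benzylic alcohol alone and returns the route to 4.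

Step 4. The Lewis acid, chelated between O1 and the formyl group at C8, may ionise the benzylic ring ether O1–C2, and elimination towards C3 or loss of material may follow before the ring recloses. The fallback removes the methyl groups before the pyran ring exists and lets the unprotected monomer dimerise as in the presumed biogenesis. Setting out from 4, BCl3 (4 equiv, CH2Cl2, −78 to 0 °C, then H2O) should cleave both ethers to give 2,4,6-trihydroxy-5-(1-hydroxy-3-methylbutyl)benzene-1,3-dicarbaldehyde F3. With NaOAc (0.2 equiv) in MeCN/H2O at 40 °C this triphenol should lose water to the quinone methide (5E)-2,4-dihydroxy-5-(3-methylbutylidene)-6-oxocyclohexa-1,3-diene-1,3-dicarbaldehyde F4. Part of F4 tautomerises to 2,4,6-trihydroxy-5-[(1E)-3-methylbut-1-en-1-yl]benzene-1,3-dicarbaldehyde F5, and the two combine in the same oxa-Diels–Alder reaction. Because the chiral acid cannot control a substrate as acidic as itself, the product is expected as the racemate of 8 and its enantiomer (2S,3S,4R)-2-(3,5-diformyl-2,4,6-trihydroxyphenyl)-5,7-dihydroxy-4-(2-methylpropyl)-3-(propan-2-yl)-3,4-dihydro-2H-1-benzopyran-6,8-dicarbaldehyde F6. Diastereomers are removed by chromatography, and preparative chromatography on a chiral stationary phase returns the route to 8.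

**Further compounds**

F1 | step 3 | (2S,3S,4R)-2-(3,5-diformyl-2-hydroxy-4,6-dimethoxyphenyl)-5,7-dimethoxy-4-(2-methylpropyl)-3-(propan-2-yl)-3,4-dihydro-2H-1-benzopyran-6,8-dicarbaldehyde | CC(C)C[C@H]1c2c(OC)c(C=O)c(OC)c(C=O)c2O[C@H](c2c(O)c(C=O)c(OC)c(C=O)c2OC)[C@H]1C(C)C
F2 | step 2 | 4-hydroxy-5-(1-hydroxy-3-methylbut-3-en-1-yl)-2,6-dimethoxybenzene-1,3-dicarbaldehyde | CC(=C)CC(O)c1c(O)c(C=O)c(OC)c(C=O)c1OC
F3 | step 4 | 2,4,6-trihydroxy-5-(1-hydroxy-3-methylbutyl)benzene-1,3-dicarbaldehyde | CC(C)CC(O)c1c(O)c(C=O)c(O)c(C=O)c1O
F4 | step 4 | (5E)-2,4-dihydroxy-5-(3-methylbutylidene)-6-oxocyclohexa-1,3-diene-1,3-dicarbaldehyde | CC(C)C/C=C1/C(=O)C(C=O)=C(O)C(C=O)=C1O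
F5 | step 4 | 2,4,6-trihydroxy-5-[(1E)-3-methylbut-1-en-1-yl]benzene-1,3-dicarbaldehyde | CC(C)/C=C/c1c(O)c(C=O)c(O)c(C=O)c1O
F6 | step 4 | (2S,3S,4R)-2-(3,5-diformyl-2,4,6-trihydroxyphenyl)-5,7-dihydroxy-4-(2-methylpropyl)-3-(propan-2-yl)-3,4-dihydro-2H-1-benzopyran-6,8-dicarbaldehyde | CC(C)C[C@H]1c2c(O)c(C=O)c(O)c(C=O)c2O[C@H](c2c(O)c(C=O)c(O)c(C=O)c2O)[C@H]1C(C)C
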